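**Plan**

- Retrosynthesis: the two hydroxyls are unmasked last (silyl ether, N-acyl oxazolidinone). The tetrahydrofuran ring (O1, C2 with the trimethoxyphenyl, C3 with CH2OH, C4 with the carbinol, C5 = CH2) is then cut at O1–C5 and C2–C3 into 3,4,5-trimethoxybenzaldehyde and an acylcyclopropane. The cyclopropane side chain is cut at the aryl–C(O) bond.
- Enabling feature: C3 carries a carboxyl-level carbon and is 1,3-related through C4 to the unsubstituted C5. C3 and C5 can therefore be stored as the third bond of a cyclopropane (C3–C4–C5), which iodide reopens to an enolate (C3) and a primary iodide (C5). O1 and C2 are the C=O of the aldehyde.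
- Forward order: chiral-pool cyclopropane half-ester, aryl ketone, carbinol, imide, one-flask ring expansion to the tetrahydrofuran (the only ring formed), reduction, desilylation.
- Stereochemistry: C4 comes from the (1S,2S)-cyclopropane and is never broken. The carbinol carbon comes from a CBS reduction. C2 and C3 arise in the key step under control of C4; the cyclopropane configuration at future C3 is erased on ring opening, so isomers converge on the all-trans ring.

Key step: step 6

Assumption: (1S,2S)-2-(methoxycarbonyl)cyclopropane-1-carboxylic acid is taken as a purchasable single enantiomer. The ring numbering O1, C2–C5 given above is used for all intermediates.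

**Route**

Step 1
Reactants: 1 (1S,2S)-2-(methoxycarbonyl)cyclopropane-1-carboxylic acid; 2 1,2-dimethoxybenzene (veratrole)
Product: 4 methyl (1S,2S)-2-(3,4-dimethoxybenzoyl)cyclopropane-1-carboxylate, via acid chloride 3 (not isolated)
Conditions: (COCl)2, cat. DMF, CH2Cl2, 0 °C to 23 °C, concentrate; then 2, AlCl3 (2.2 equiv), CH2Cl2, 0 °C
Reagents that add atoms: none
Why: Acid chloride formation followed by Friedel–Crafts acylation, which should attack veratrole para to one methoxy group and leave the two cyclopropane stereocentres unchanged, since they carry no leaving group and are not enolised here.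

Step 2
Reactants: 4 methyl (1S,2S)-2-(3,4-dimethoxybenzoyl)cyclopropane-1-carboxylate
Product: 5 methyl (1S,2S)-2-[(S)-(3,4-dimethoxyphenyl)(hydroxy)methyl]cyclopropane-1-carboxylate
Conditions: (R)-Me-CBS (0.15 equiv), BH3·SMe2, THF, −20 °C; MeOH quench
Reagents that add atoms: none
Why: Corey–Bakshi–Shibata reduction with (R)-1-methyl-3,3-diphenyltetrahydro-1H,3H-pyrrolo[1,2-c][1,3,2]oxazaborole, in which the aryl group should act as the large and the cyclopropyl as the small substituent, so that hydride is delivered under reagent control to give the (S)-carbinol while the ester survives borane at this temperature.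

Step 3
Reactants: 5 methyl (1S,2S)-2-[(S)-(3,4-dimethoxyphenyl)(hydroxy)methyl]cyclopropane-1-carboxylate
Product: 6 methyl (1S,2S)-2-[(S)-{[tert-butyl(dimethyl)silyl]oxy}(3,4-dimethoxyphenyl)methyl]cyclopropane-1-carboxylate
Conditions: TBSCl, imidazole, DMF, 23 °C
Reagents that add atoms: tert-butyldimethylsilyl chloride, CC(C)(C)[Si](C)(C)Cl
Why: Silyl ether formation under non-acidic conditions (the electron-rich cyclopropyl carbinol would ionise under acid) masks the hydroxyl that would otherwise lactonise onto the acyl group once the ring is opened in step 6.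

Step 4
Reactants: 6 methyl (1S,2S)-2-[(S)-{[tert-butyl(dimethyl)silyl]oxy}(3,4-dimethoxyphenyl)methyl]cyclopropane-1-carboxylate
Product: 7 (1S,2S)-2-[(S)-{[tert-butyl(dimethyl)silyl]oxy}(3,4-dimethoxyphenyl)methyl]cyclopropane-1-carboxylic acid
Conditions: LiOH·H2O, THF/MeOH/H2O, 0 °C to 23 °C; cold dilute HCl to pH 4
Reagents that add atoms: lithium hydroxide, [Li+].[OH-]
Why: Saponification of the methyl ester should proceed cleanly, and any epimerisation alpha to the carboxyl is harmless because that centre is erased in step 6.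

Step 5
Reactants: 7 (1S,2S)-2-[(S)-{[tert-butyl(dimethyl)silyl]oxy}(3,4-dimethoxyphenyl)methyl]cyclopropane-1-carboxylic acid; 8 1,3-oxazolidin-2-one
Product: 10 3-{(1S,2S)-2-[(S)-{[tert-butyl(dimethyl)silyl]oxy}(3,4-dimethoxyphenyl)methyl]cyclopropane-1-carbonyl}-1,3-oxazolidin-2-one, via mixed pivalic anhydride 9 (not isolated)
Conditions: PivCl, Et3N, THF, −20 °C; then 8, LiCl, 23 °C
Reagents that add atoms: none
Why: N-acylation of the oxazolidinone through the mixed anhydride (LiCl/Et3N protocol) should install a two-point-binding imide that activates the cyclopropane and can later be reduced off to CH2OH.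

Step 6
Reactants: 10 3-{(1S,2S)-2-[(S)-{[tert-butyl(dimethyl)silyl]oxy}(3,4-dimethoxyphenyl)methyl]cyclopropane-1-carbonyl}-1,3-oxazolidin-2-one; 11 3,4,5-trimethoxybenzaldehyde
Product: 14 3-{[(2R,3R,4R)-4-[(S)-{[tert-butyl(dimethyl)silyl]oxy}(3,4-dimethoxyphenyl)methyl]-2-(3,4,5-trimethoxyphenyl)tetrahydrofuran-3-yl]carbonyl}-1,3-oxazolidin-2-one, via iodomagnesium enolate 12 (not isolated), via iodomagnesium aldolate 13 (not isolated)
Conditions: MgI2 (1.5 equiv), 11 (1.5 equiv), THF, 70 °C, sealed tube; then DBU (0.3 equiv), 23 °C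
Reagents that add atoms: none
Why: Proposed new method: MgI2 binds both imide carbonyls of 10 and iodide opens the activated cyclopropane by SN2 attack at its unsubstituted CH2 (future C5), giving the gamma-iodo Z-enolate 12 and erasing the configuration at future C3 so that any cis/trans mixture of the cyclopropane converges; 12 then adds to aldehyde 11 (C2–C3 bond) and the magnesium alkoxide 13 displaces the primary iodide (O1–C5 bond), returning MgI2. The closest known reaction types are the MgI2-mediated ring expansion of acylcyclopropanes with imines to pyrrolidines and the Lewis acid/iodide ring-opening aldol (halo-aldol) of cyclopropyl ketones and of unsaturated N-acyloxazolidinones; new here is a saturated cyclopropyl imide reacting with an aldehyde and closing to the tetrahydrofuran in the same flask. The tetrahydrofuran is the only ring closed, by 5-exo-tet O-alkylation. C4 and the carbinol carbon are not touched; C3 should be set by A(1,3) strain in the Z-enolate, which turns the C4–H bond into the enolate plane and leaves open the face carrying the CH2I arm, anti to the bulky silyloxybenzyl group (3,4-trans), and C2 by a closed syn-aldol transition state (2,3-trans after closure). Because the magnesium aldol is reversible and C3 stays epimerisable alpha to the imide (DBU), aldolate diastereomers and C3 epimers should drain into the all-trans ring, in which all three substituents are pseudo-equatorial. The step needs iodide attack at CH2 and not at the substituted ring carbon (secured by primary versus branched, oxygen-bearing centre) and enolate formation toward C3 only (secured because the other oxygenated carbon is a silyl ether and not a ketone).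

Step 7
Reactants: 14 3-{[(2R,3R,4R)-4-[(S)-{[tert-butyl(dimethyl)silyl]oxy}(3,4-dimethoxyphenyl)methyl]-2-(3,4,5-trimethoxyphenyl)tetrahydrofuran-3-yl]carbonyl}-1,3-oxazolidin-2-one
Product: 15 [(2R,3S,4R)-4-[(S)-{[tert-butyl(dimethyl)silyl]oxy}(3,4-dimethoxyphenyl)methyl]-2-(3,4,5-trimethoxyphenyl)tetrahydrofuran-3-yl]methanol
Conditions: LiBH4, MeOH (2 equiv), THF, 0 °C
Reagents that add atoms: none
Why: Reductive cleavage of the N-acyloxazolidinone with LiBH4 should give the primary alcohol directly and leave the silyl ether, the aryl ethers and the ring stereocentres untouched (the change of descriptor at C3 is a priority change only).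

Step 8
Reactants: 15 [(2R,3S,4R)-4-[(S)-{[tert-butyl(dimethyl)silyl]oxy}(3,4-dimethoxyphenyl)methyl]-2-(3,4,5-trimethoxyphenyl)tetrahydrofuran-3-yl]methanol
Product: 16 [(2R,3S,4R)-4-[(S)-(3,4-dimethoxyphenyl)(hydroxy)methyl]-2-(3,4,5-trimethoxyphenyl)tetrahydrofuran-3-yl]methanol (CNP0172668.1)
Conditions: Bu4NF, THF, 0 °C to 23 °C
Reagents that add atoms: none
Why: Fluoride-mediated desilylation under near-neutral conditions is chosen because both benzylic C–O bonds of the product would ionise under acid.

**Compound list**

1 | (1S,2S)-2-(methoxycarbonyl)cyclopropane-1-carboxylic acid | COC(=O)[C@H]1C[C@@H]1C(=O)O | starting material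
2 | 1,2-dimethoxybenzene (veratrole) | COc1ccccc1OC | starting material
3 | methyl (1S,2S)-2-(chlorocarbonyl)cyclopropane-1-carboxylate | COC(=O)[C@H]1C[C@@H]1C(=O)Cl | intermediate
4 | methyl (1S,2S)-2-(3,4-dimethoxybenzoyl)cyclopropane-1-carboxylate | COC(=O)[C@H]1C[C@@H]1C(=O)c1ccc(OC)c(OC)c1 | intermediate
5 | methyl (1S,2S)-2-[(S)-(3,4-dimethoxyphenyl)(hydroxy)methyl]cyclopropane-1-carboxylate | COC(=O)[C@H]1C[C@@H]1[C@H](O)c1ccc(OC)c(OC)c1 | intermediate
6 | methyl (1S,2S)-2-[(S)-{[tert-butyl(dimethyl)silyl]oxy}(3,4-dimethoxyphenyl)methyl]cyclopropane-1-carboxylate | COC(=O)[C@H]1C[C@@H]1[C@H](O[Si](C)(C)C(C)(C)C)c1ccc(OC)c(OC)c1 | intermediate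
7 | (1S,2S)-2-[(S)-{[tert-butyl(dimethyl)silyl]oxy}(3,4-dimethoxyphenyl)methyl]cyclopropane-1-carboxylic acid | OC(=O)[C@H]1C[C@@H]1[C@H](O[Si](C)(C)C(C)(C)C)c1ccc(OC)c(OC)c1 | intermediate
8 | 1,3-oxazolidin-2-one | O=C1NCCO1 | starting material
9 | (1S,2S)-2-[(S)-{[tert-butyl(dimethyl)silyl]oxy}(3,4-dimethoxyphenyl)methyl]cyclopropane-1-carboxylic 2,2-dimethylpropanoic anhydride | CC(C)(C)C(=O)OC(=O)[C@H]1C[C@@H]1[C@H](O[Si](C)(C)C(C)(C)C)c1ccc(OC)c(OC)c1 | intermediate
10 | 3-{(1S,2S)-2-[(S)-{[tert-butyl(dimethyl)silyl]oxy}(3,4-dimethoxyphenyl)methyl]cyclopropane-1-carbonyl}-1,3-oxazolidin-2-one | O=C([C@H]1C[C@@H]1[C@H](O[Si](C)(C)C(C)(C)C)c1ccc(OC)c(OC)c1)N1CCOC1=O | intermediate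
11 | 3,4,5-trimethoxybenzaldehyde | COc1cc(C=O)cc(OC)c1OC | starting material
12 | iodomagnesium (Z)-enolate of 3-[(3S,4S)-4-{[tert-butyl(dimethyl)silyl]oxy}-4-(3,4-dimethoxyphenyl)-3-(iodomethyl)butanoyl]-1,3-oxazolidin-2-one | O=C1OCCN1/C(O[Mg]I)=C/[C@H](CI)[C@H](O[Si](C)(C)C(C)(C)C)c1ccc(OC)c(OC)c1 | intermediate
13 | iodomagnesium alkoxide of 3-[(2R,3S,4S)-4-{[tert-butyl(dimethyl)silyl]oxy}-4-(3,4-dimethoxyphenyl)-2-[(R)-hydroxy(3,4,5-trimethoxyphenyl)methyl]-3-(iodomethyl)butanoyl]-1,3-oxazolidin-2-one | COc1cc(cc(OC)c1OC)[C@H](O[Mg]I)[C@H](C(=O)N1CCOC1=O)[C@H](CI)[C@H](O[Si](C)(C)C(C)(C)C)c1ccc(OC)c(OC)c1 | intermediate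
14 | 3-{[(2R,3R,4R)-4-[(S)-{[tert-butyl(dimethyl)silyl]oxy}(3,4-dimethoxyphenyl)methyl]-2-(3,4,5-trimethoxyphenyl)tetrahydrofuran-3-yl]carbonyl}-1,3-oxazolidin-2-one | COc1ccc([C@@H](O[Si](C)(C)C(C)(C)C)[C@H]2CO[C@@H](c3cc(OC)c(OC)c(OC)c3)[C@@H]2C(=O)N4CCOC4=O)cc1OC | intermediate
15 | [(2R,3S,4R)-4-[(S)-{[tert-butyl(dimethyl)silyl]oxy}(3,4-dimethoxyphenyl)methyl]-2-(3,4,5-trimethoxyphenyl)tetrahydrofuran-3-yl]methanol | COc1ccc([C@@H](O[Si](C)(C)C(C)(C)C)[C@H]2CO[C@@H](c3cc(OC)c(OC)c(OC)c3)[C@@H]2CO)cc1OC | intermediate
16 | [(2R,3S,4R)-4-[(S)-(3,4-dimethoxyphenyl)(hydroxy)methyl]-2-(3,4,5-trimethoxyphenyl)tetrahydrofuran-3-yl]methanol | COc1ccc([C@@H](O)[C@H]2CO[C@@H](c3cc(OC)c(OC)c(OC)c3)[C@@H]2CO)cc1OC | target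

**Count**

Total steps: 8. Longest linear sequence: 8 steps (from 1).

**Steps most likely to fail**

Step 6 (Proposed new method). What may go wrong: iodide opening of a cyclopropane that carries only one acyl activator may be slow, so that iodide attack on the oxazolidinone ring or Lewis-acid O-demethylation of the aldehyde competes. If the aldol does not equilibrate before ring closure, the C2/C4 relationship may also be lost.

Step 2. What may go wrong: poor facial selectivity in the ketone reduction, because the ester-bearing cyclopropyl group may not behave as the small substituent or the existing stereocentres may be mismatched with the catalyst. Fallback: the stereocentre is obtained by separation and recycling instead of reagent control, setting out from 4 and returning at 5. Luche reduction (NaBH4, CeCl3·7H2O, MeOH, −40 °C) should give 5 together with its carbinol epimer methyl (1S,2S)-2-[(R)-(3,4-dimethoxyphenyl)(hydroxy)methyl]cyclopropane-1-carboxylate F1. The two are diastereomers because the cyclopropane is enantiopure, so they should separate on silica; F1 is reoxidised to 4 with MnO2 in CH2Cl2 and recycled.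

Step 1. What may go wrong: chloride opening of the doubly acyl-substituted cyclopropane and cleavage of an aryl methyl ether under AlCl3. Fallback: the aryl–carbonyl bond is made by cross-coupling instead of electrophilic substitution, setting out from acid chloride 3 and returning at 4. Anhydrous acyl Suzuki–Miyaura coupling of 3 with commercial (3,4-dimethoxyphenyl)boronic acid (Pd(PPh3)4, Cs2CO3, toluene, 90 °C) should give 4 without a strong Lewis acid; no new compound is made on the way (F0).

**Further compounds**

F1 | step 2 | methyl (1S,2S)-2-[(R)-(3,4-dimethoxyphenyl)(hydroxy)methyl]cyclopropane-1-carboxylate | COC(=O)[C@H]1C[C@@H]1[C@@H](O)c1ccc(OC)c(OC)c1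
F0 | step 1 | none | none
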